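The C2-symmetric target is assembled from two copies of one C15 phosphonium salt and the C10 trienedial. Everything rests on cutting the cyclohexane ring C1–C6 (carotenoid numbering) into two three-carbon halves: C2–C3–C4, a silylated hydroxyacetone, and C5–C6–C1 with C7, an acyclic, achiral ethylidene acetoacetate used as E/Z mixture. The cut exploits the oxygen on C3, which makes C2 and C4 donors, and C7 on C6, which makes C5 and C1 acceptors. One amine-catalysed Michael/aldol-condensation domino closes the ring, brings in O4 and sets C4 and C5. Hydride then sets C3, equilibration C6, and a cuprate adds the second C1 methyl.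

Key step: step 2

Remark: the comments use carotenoid numbering (C1 = CMe2, C3/C4 = oxygenated carbons, C5 = CHMe, C6 bears the chain). The sense of induction in step 2 is assigned by analogy with the syn-selective nitroalkene additions of the same catalyst class. The target is released as the free bis(hydrogen sulfate) drawn, although it would be stored as its disodium salt.

Step 1
Reactants: 1 acetaldehyde; 2 ethyl acetoacetate
Product: 3 ethyl 2-ethylidene-3-oxobutanoate (E/Z mixture)
Conditions: piperidine (cat.), AcOH (cat.), 4 Å MS, CH2Cl2, −10 to 0 °C, 1 in excess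
Reagents that add atoms: none
Why: Knoevenagel condensation of an aldehyde with an active methylene compound; low temperature and excess aldehyde hold back a second (Michael) addition, and the E/Z composition does not matter for step 2.

Step 2
Reactants: 3 ethyl 2-ethylidene-3-oxobutanoate; 4 1-[(tert-butyldimethylsilyl)oxy]propan-2-one
Product: 7 ethyl (5S,6R)-5-[(tert-butyldimethylsilyl)oxy]-2,6-dimethyl-4-oxocyclohex-2-ene-1-carboxylate (C1 epimers), via Michael adduct 5 (not isolated), via cyclic aldol 6 (not isolated)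
Conditions: (S)-1-[3,5-bis(trifluoromethyl)phenyl]-3-(pyrrolidin-2-ylmethyl)thiourea (20 mol %), PhCO2H (20 mol %), 4 in excess, slow addition of 3, toluene, 0 °C to rt, then 45 °C
Reagents that add atoms: none
Why: The pyrrolidine nitrogen condenses with 4 to the more substituted, oxygen-stabilised (E)-enamine, whose carbon (future C4) adds to the β-carbon of 3 (future C5) while the thiourea holds the two carbonyl groups of 3; after hydrolysis to 5 the amine re-enters on the methyl side (future C2), this enamine adds to the acetyl C=O (future C1) to give 6, and loss of water gives 7. The closest known reaction types are the Michael/aldol condensation of alkylidene acetoacetates with methyl ketones that leads to Hagemann-type esters, and the enamine-catalysed Michael addition of ketones to alkylidene malonates and nitroalkenes (organocatalytic formal [3+3] annulation). The one ring that is closed, the future cyclohexane C1–C6, forms in the 6-(enolendo)-exo-trig mode. C4 and C5 are set together in the synclinal enamine transition state, in which the (S)-pyrrolidine side arm covers one enamine face and delivers the acceptor, so the syn adduct (4S,5R) is expected by analogy with nitrostyrene additions of this catalyst class, whereas the ester-bearing C6 is a vinylogous β-keto ester centre that stays labile and is left open. The step needs attack through the oxygenated carbon of 4 and not its methyl group, which the donor oxygen on the enamine secures, and aldol closure onto the acetoacetate ketone and not the reverse, which follows the known closure of acetoacetate-derived 1,5-diketones, where the β-keto ester enolises toward C6 and never toward its methyl group. The E and Z isomers of 3 differ only in which acyl group lies cis to the methyl group and interconvert by reversible amine addition, so both should funnel into the same C5 configuration.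

Step 3
Reactants: 7 enone ester
Product: 9 ethyl (5S,6R)-5-[(tert-butyldimethylsilyl)oxy]-2,2,6-trimethyl-4-oxocyclohexane-1-carboxylate (C1 epimers), via TMS enol ether 8 (not isolated)
Conditions: Me2CuLi, TMSCl, Et2O–THF, −78 to −30 °C; then 0.5 M citric acid, THF, 0 °C
Reagents that add atoms: lithium dimethylcuprate [Li+].C[Cu-]C; chlorotrimethylsilane C[Si](C)(C)Cl (its silicon stays only in 8)
Why: TMSCl-accelerated Gilman conjugate addition should outrun deprotonation of the acidic γ-H and builds the quaternary C1, which is no stereocentre because it then carries two methyl groups, while C4 and C5 are untouched at low temperature.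

Step 4
Reactants: 9 keto ester
Product: 10 ethyl (4R,5S,6R)-5-[(tert-butyldimethylsilyl)oxy]-4-hydroxy-2,2,6-trimethylcyclohexane-1-carboxylate (C1 epimers)
Conditions: L-Selectride, THF, −78 °C; H2O quench at low temperature
Reagents that add atoms: none
Why: Substrate-controlled ketone reduction with a bulky trialkylborohydride: the axial C1 methyl blocks the axial trajectory, hydride enters from the equatorial side and the new C3–OH should be axial and cis to the equatorial O4 (3R), while a C4 epimer with axial silyloxy group would be shielded on both faces and stay behind.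

Step 5
Reactants: 10 hydroxy ester
Product: 12 (1R,4R,5S,6R)-5-[(tert-butyldimethylsilyl)oxy]-4-hydroxy-2,2,6-trimethylcyclohexane-1-carbaldehyde, via aldehyde epimer mixture 11 (not isolated)
Conditions: DIBAL-H (2.2 equiv), CH2Cl2, −78 °C; aqueous work-up; then K2CO3 (cat.), MeOH, rt
Reagents that add atoms: none
Why: Partial DIBAL reduction of the ester through the cold-stable aluminium hemiacetal, followed by base equilibration of the α-centre, in which the formyl group settles equatorial and trans to the C5 methyl, sets C6 (R) from both epimers.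

Step 6
Reactants: 12 aldehyde; 13 ethyl (2E)-4-(diethoxyphosphoryl)-3-methylbut-2-enoate
Product: 14 ethyl (2E,4E)-5-[(1R,4R,5S,6R)-5-[(tert-butyldimethylsilyl)oxy]-4-hydroxy-2,2,6-trimethylcyclohexyl]-3-methylpenta-2,4-dienoate
Conditions: LiHMDS (2.2 equiv), THF–DMPU, −78 to 0 °C
Reagents that add atoms: none
Why: Horner–Wadsworth–Emmons olefination with a vinylogous phosphonoacetate should give the new C7=C8 bond E and keep C9=C10 E, and the equatorial aldehyde reacts faster than its axial epimer, so C6 stays trans; a base-induced silyl shift between O4 and O3 would be harmless because both oxygens are freed in step 8.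

Step 7
Reactants: 14 dienoate
Product: 15 (2E,4E)-5-[(1R,4R,5S,6R)-5-[(tert-butyldimethylsilyl)oxy]-4-hydroxy-2,2,6-trimethylcyclohexyl]-3-methylpenta-2,4-dien-1-ol
Conditions: DIBAL-H (3.5 equiv), CH2Cl2, −78 to −20 °C
Reagents that add atoms: none
Why: DIBAL 1,2-reduction of a conjugated ester to the allylic alcohol, which leaves the diene, the silyl ether and all stereocentres unchanged.

Step 8
Reactants: 15 dienol
Product: 16 [(2E,4E)-5-[(1R,4R,5S,6R)-4,5-dihydroxy-2,2,6-trimethylcyclohexyl]-3-methylpenta-2,4-dienyl]triphenylphosphonium bromide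
Conditions: PPh3·HBr (1.3 equiv), MeOH, rt to 40 °C
Reagents that add atoms: triphenylphosphine hydrobromide [Br-].c1ccc(cc1)[PH+](c1ccccc1)c1ccccc1
Why: Standard Wittig-salt formation from an allylic alcohol, in which PPh3 traps the pentadienyl cation at its primary end; the acidic methanol should solvolyse the TBS ether at the same time, and the secondary non-allylic alcohols are inert.

Step 9
Reactants: 16 C15 phosphonium bromide (2.1 equiv); 17 (2E,4E,6E)-2,7-dimethylocta-2,4,6-trienedial
Product: 18 (all-E,3R,4S,5R,6R,3'R,4'S,5'R,6'R)-5,6,5',6'-tetrahydro-β,β-carotene-3,4,3',4'-tetrol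
Conditions: NaOMe, MeOH–CH2Cl2, 0 °C to rt, Ar, dark; then EtOH, reflux (Z to E equilibration)
Reagents that add atoms: none
Why: Double Wittig olefination (C15 + C10 + C15) tolerates free hydroxyl groups as in xanthophyll manufacture, and any 11Z/11'Z isomers should equilibrate thermally to the all-E polyene without touching the ring stereocentres.

Step 10
Reactants: 18 tetrol
Product: 20 (all-E,3R,4S,5R,6R,3'R,4'S,5'R,6'R)-5,6,5',6'-tetrahydro-β,β-carotene-3,4,3',4'-tetrol 4,4'-bis(hydrogen sulfate) (CNP0202532.2), via bis-stannylene acetal 19 (not isolated)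
Conditions: Bu2SnO (2.2 equiv), MeOH, reflux, evaporate; SO3·NMe3 (2.4 equiv), THF–dioxane, rt, Ar, dark; Dowex 50W (H+), MeOH, 0 °C, short contact
Reagents that add atoms: sulfur trioxide–trimethylamine complex C[N+](C)(C)S(=O)(=O)[O-]; dibutyltin oxide CCCC[Sn](=O)CCCC (its tin stays only in 19)
Why: Stannylene-acetal-mediated regioselective sulfation of a cis-1,2-diol, as used on carbohydrates, activates the equatorial oxygen O4, while the axial O3 is also shielded by the syn-axial C1 methyl; no stereocentre is touched.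

Compound list
1 | acetaldehyde | CC=O | starting material
2 | ethyl acetoacetate | CCOC(=O)CC(C)=O | starting material
3 | ethyl 2-ethylidene-3-oxobutanoate (E/Z mixture) | CC=C(C(C)=O)C(=O)OCC | intermediate
4 | 1-[(tert-butyldimethylsilyl)oxy]propan-2-one | CC(=O)CO[Si](C)(C)C(C)(C)C | starting material
5 | ethyl (3R,4S)-2-acetyl-4-[(tert-butyldimethylsilyl)oxy]-3-methyl-5-oxohexanoate (C2 labile) | CCOC(=O)C(C(C)=O)[C@@H](C)[C@H](O[Si](C)(C)C(C)(C)C)C(C)=O | intermediate
6 | ethyl (5S,6R)-5-[(tert-butyldimethylsilyl)oxy]-2-hydroxy-2,6-dimethyl-4-oxocyclohexane-1-carboxylate (C1 and C2 open) | CCOC(=O)C1[C@@H](C)[C@H](O[Si](C)(C)C(C)(C)C)C(=O)CC1(C)O | intermediate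
7 | ethyl (5S,6R)-5-[(tert-butyldimethylsilyl)oxy]-2,6-dimethyl-4-oxocyclohex-2-ene-1-carboxylate (C1 epimers) | CCOC(=O)C1[C@@H](C)[C@H](O[Si](C)(C)C(C)(C)C)C(=O)C=C1C | intermediate
8 | ethyl (5S,6R)-5-[(tert-butyldimethylsilyl)oxy]-2,2,6-trimethyl-4-[(trimethylsilyl)oxy]cyclohex-3-ene-1-carboxylate (C1 epimers) | CCOC(=O)C1[C@@H](C)[C@H](O[Si](C)(C)C(C)(C)C)C(O[Si](C)(C)C)=CC1(C)C | intermediate
9 | ethyl (5S,6R)-5-[(tert-butyldimethylsilyl)oxy]-2,2,6-trimethyl-4-oxocyclohexane-1-carboxylate (C1 epimers) | CCOC(=O)C1[C@@H](C)[C@H](O[Si](C)(C)C(C)(C)C)C(=O)CC1(C)C | intermediate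
10 | ethyl (4R,5S,6R)-5-[(tert-butyldimethylsilyl)oxy]-4-hydroxy-2,2,6-trimethylcyclohexane-1-carboxylate (C1 epimers) | CCOC(=O)C1[C@@H](C)[C@H](O[Si](C)(C)C(C)(C)C)[C@H](O)CC1(C)C | intermediate
11 | (4R,5S,6R)-5-[(tert-butyldimethylsilyl)oxy]-4-hydroxy-2,2,6-trimethylcyclohexane-1-carbaldehyde (C1 epimer mixture) | O=CC1[C@@H](C)[C@H](O[Si](C)(C)C(C)(C)C)[C@H](O)CC1(C)C | intermediate
12 | (1R,4R,5S,6R)-5-[(tert-butyldimethylsilyl)oxy]-4-hydroxy-2,2,6-trimethylcyclohexane-1-carbaldehyde | O=C[C@@H]1[C@@H](C)[C@H](O[Si](C)(C)C(C)(C)C)[C@H](O)CC1(C)C | intermediate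
13 | ethyl (2E)-4-(diethoxyphosphoryl)-3-methylbut-2-enoate (triethyl 3-methyl-4-phosphonocrotonate) | CCOC(=O)/C=C(\C)CP(=O)(OCC)OCC | starting material
14 | ethyl (2E,4E)-5-[(1R,4R,5S,6R)-5-[(tert-butyldimethylsilyl)oxy]-4-hydroxy-2,2,6-trimethylcyclohexyl]-3-methylpenta-2,4-dienoate | CCOC(=O)/C=C(C)/C=C/[C@@H]1[C@@H](C)[C@H](O[Si](C)(C)C(C)(C)C)[C@H](O)CC1(C)C | intermediate
15 | (2E,4E)-5-[(1R,4R,5S,6R)-5-[(tert-butyldimethylsilyl)oxy]-4-hydroxy-2,2,6-trimethylcyclohexyl]-3-methylpenta-2,4-dien-1-ol | OC/C=C(C)/C=C/[C@@H]1[C@@H](C)[C@H](O[Si](C)(C)C(C)(C)C)[C@H](O)CC1(C)C | intermediate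
16 | [(2E,4E)-5-[(1R,4R,5S,6R)-4,5-dihydroxy-2,2,6-trimethylcyclohexyl]-3-methylpenta-2,4-dienyl]triphenylphosphonium bromide | [Br-].C(/C=C(C)/C=C/[C@@H]1[C@@H](C)[C@H](O)[C@H](O)CC1(C)C)[P+](c1ccccc1)(c1ccccc1)c1ccccc1 | intermediate
17 | (2E,4E,6E)-2,7-dimethylocta-2,4,6-trienedial | O=C/C(C)=C/C=C/C=C(C)/C=O | starting material
18 | (all-E,3R,4S,5R,6R,3'R,4'S,5'R,6'R)-5,6,5',6'-tetrahydro-β,β-carotene-3,4,3',4'-tetrol | CC(/C=C/C=C(C)/C=C/[C@@H]1[C@@H](C)[C@H](O)[C@H](O)CC1(C)C)=C\C=C\C=C(C)\C=C\C=C(C)\C=C\[C@@H]1[C@@H](C)[C@H](O)[C@H](O)CC1(C)C | intermediate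
19 | 3,4:3',4'-bis-O-(dibutylstannylene) acetal of 18 | CC(/C=C/C=C(C)/C=C/[C@@H]1[C@@H](C)[C@@H]2O[Sn](CCCC)(CCCC)O[C@@H]2CC1(C)C)=C\C=C\C=C(C)\C=C\C=C(C)\C=C\[C@@H]1[C@@H](C)[C@@H]2O[Sn](CCCC)(CCCC)O[C@@H]2CC1(C)C | intermediate
20 | (all-E,3R,4S,5R,6R,3'R,4'S,5'R,6'R)-5,6,5',6'-tetrahydro-β,β-carotene-3,4,3',4'-tetrol 4,4'-bis(hydrogen sulfate) | CC(/C=C/C=C(C)/C=C/[C@@H]1[C@@H](C)[C@H](OS(=O)(=O)O)[C@H](O)CC1(C)C)=C\C=C\C=C(C)\C=C\C=C(C)\C=C\[C@@H]1[C@@H](C)[C@H](OS(=O)(=O)O)[C@H](O)CC1(C)C | target

Total step count: 10. Longest linear sequence: 10 (steps 1–10).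

Steps most likely to fail

Step 2.
- What may go wrong:
  - The enamine may form and react on the methyl side of 4.
  - The catalyst may be tied up by the β-keto ester.
  - Facial discrimination at C5 may be poor because its substituent is only a methyl group.
  - C4 may epimerise under the amine/acid conditions.
  - The aldol closure may run in the reverse sense.
- Fallback (sets out from 3 and 4, comes back at 7): 4 is converted with TMSOTf/Et3N into the regiodefined (Z)-1-[(tert-butyldimethylsilyl)oxy]-2-[(trimethylsilyl)oxy]prop-1-ene F1. A Cu(II)–tBu-bis(oxazoline)-catalysed Mukaiyama–Michael addition of F1 to 3 follows, in which the chiral Lewis acid chelates the two carbonyl groups of the acceptor and controls the C5 face directly. This should give 5 in isolated form, and pyrrolidinium acetate then closes 5 to 7.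

Step 3.
- What may go wrong: deprotonation of the vinylogous β-keto ester hydrogen may compete with addition, and attack at the fully substituted β-carbon next to a branched carbon may be sluggish.
- Fallback (sets out from 7, comes back at 9):
  - Luche reduction of 7 gives ethyl (5S,6R)-5-[(tert-butyldimethylsilyl)oxy]-4-hydroxy-2,6-dimethylcyclohex-2-ene-1-carboxylate F2.
  - Hydroxyl-directed Simmons–Smith cyclopropanation (Et2Zn, CH2I2) gives ethyl (3R,4S)-4-[(tert-butyldimethylsilyl)oxy]-5-hydroxy-1,3-dimethylbicyclo[4.1.0]heptane-2-carboxylate F3.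
  - Hydrogenolysis of the least hindered cyclopropane bond (H2, PtO2, AcOH) gives ethyl (5S,6R)-5-[(tert-butyldimethylsilyl)oxy]-4-hydroxy-2,2,6-trimethylcyclohexane-1-carboxylate as carbinol epimers F4.
  - Dess–Martin oxidation returns to 9.

Step 10.
- What may go wrong: discrimination between O4 and O3 may be incomplete, over-sulfation may occur, and the polyene may isomerise or degrade during heating with the tin oxide or on contact with the acidic resin.
- Fallback (sets out from 18, comes back at 20):
  - Trimethyl orthoacetate with a trace of CSA converts both cis-diols into the 3,4:3',4'-bis-O-(1-methoxyethylidene) derivative F5.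
  - Brief treatment with aqueous acetic acid opens each orthoester to the axial ester and the free equatorial alcohol, giving the 3,3'-di-O-acetate F6.
  - SO3·pyridine then can only sulfate O4 and O4', giving the 3,3'-di-O-acetyl 4,4'-bis(hydrogen sulfate) F7.
  - K2CO3 in MeOH followed by cold H+ exchange gives 20.

Further compounds
F1 | step 2 | (Z)-1-[(tert-butyldimethylsilyl)oxy]-2-[(trimethylsilyl)oxy]prop-1-ene | C/C(O[Si](C)(C)C)=C/O[Si](C)(C)C(C)(C)C
F2 | step 3 | ethyl (5S,6R)-5-[(tert-butyldimethylsilyl)oxy]-4-hydroxy-2,6-dimethylcyclohex-2-ene-1-carboxylate | CCOC(=O)C1[C@@H](C)[C@H](O[Si](C)(C)C(C)(C)C)C(O)C=C1C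
F3 | step 3 | ethyl (3R,4S)-4-[(tert-butyldimethylsilyl)oxy]-5-hydroxy-1,3-dimethylbicyclo[4.1.0]heptane-2-carboxylate | CCOC(=O)C1[C@@H](C)[C@H](O[Si](C)(C)C(C)(C)C)C(O)C2CC21C
F4 | step 3 | ethyl (5S,6R)-5-[(tert-butyldimethylsilyl)oxy]-4-hydroxy-2,2,6-trimethylcyclohexane-1-carboxylate (carbinol epimers) | CCOC(=O)C1[C@@H](C)[C@H](O[Si](C)(C)C(C)(C)C)C(O)CC1(C)C
F5 | step 10 | 3,4:3',4'-bis-O-(1-methoxyethylidene) derivative of 18 | CC(/C=C/C=C(C)/C=C/[C@@H]1[C@@H](C)[C@@H]2OC(C)(OC)O[C@@H]2CC1(C)C)=C\C=C\C=C(C)\C=C\C=C(C)\C=C\[C@@H]1[C@@H](C)[C@@H]2OC(C)(OC)O[C@@H]2CC1(C)C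
F6 | step 10 | 3,3'-di-O-acetate of 18 | CC(/C=C/C=C(C)/C=C/[C@@H]1[C@@H](C)[C@H](O)[C@H](OC(C)=O)CC1(C)C)=C\C=C\C=C(C)\C=C\C=C(C)\C=C\[C@@H]1[C@@H](C)[C@H](O)[C@H](OC(C)=O)CC1(C)C
F7 | step 10 | 3,3'-di-O-acetyl 4,4'-bis(hydrogen sulfate) of 18 | CC(/C=C/C=C(C)/C=C/[C@@H]1[C@@H](C)[C@H](OS(=O)(=O)O)[C@H](OC(C)=O)CC1(C)C)=C\C=C\C=C(C)\C=C\C=C(C)\C=C\[C@@H]1[C@@H](C)[C@H](OS(=O)(=O)O)[C@H](OC(C)=O)CC1(C)C
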